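## Retrosynthetic overview (numbers follow the forward route)

1. Target 7 ⇒ open-chain, achiral imidazolone amide 5 (the urea analogue of dihydrooroidin); both aminal C–N bonds are cut in one oxidative step.
2. Forward: Br⁺ oxidises the imidazolone C4=C5; the amide N closes the pyrrolidine at C4 (quaternary centre, set by a chiral phosphoric acid); the pyrrole N then closes the pyrazinone at C5 (cis fusion enforced).
3. 5 ⇒ amine 3 + trichloroacetyl-dibromopyrrole 4 (amide bond).
4. 3 ⇒ L-ornithine methyl ester 1 (ester → aldehyde 2, then cyanate closes the imidazolone).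
5. Ring order: imidazolone (step 1) → pyrrolidine → pyrazinone (both step 3); the pyrrole ring is bought in 4.

Assumption: the facial sense of induction of the phosphoric acid in step 3 cannot be predicted from precedent; the enantiomer of TRIP is chosen, from the result of the first run, so that the drawn configuration is formed.

## Route

Step 1
Reactants: 1 L-ornithine methyl ester dihydrochloride
Product: 3 4-(3-aminopropyl)-1,3-dihydro-2H-imidazol-2-one hydrochloride, via (2S)-2,5-diaminopentanal dihydrochloride 2 (not isolated)
Conditions: 5% Na(Hg), H2O, aq. HCl to hold pH 1.5–2.5, 0–5 °C; decant Hg; then KOCN (1.05 equiv), pH 4.5, rt → 70 °C; acidify (pH 1–2), concentrate, crystallise from EtOH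
Reagents that add atoms: potassium cyanate, [K+].[O-]C#N
Why: Akabori reduction (sodium amalgam on the protonated α-amino ester stops at the aldehyde hydrate) followed by a Marckwald-type condensation, in which cyanate at pH 4.5 carbamoylates only the much less basic α-amine and the ureido aldehyde closes and dehydrates to the imidazol-2-one; the ornithine stereocentre is destroyed here on purpose.

Step 2
Reactants: 3 4-(3-aminopropyl)-1,3-dihydro-2H-imidazol-2-one hydrochloride; 4 2,2,2-trichloro-1-(4,5-dibromo-1H-pyrrol-2-yl)ethan-1-one
Product: 5 4,5-dibromo-N-[3-(2-oxo-2,3-dihydro-1H-imidazol-4-yl)propyl]-1H-pyrrole-2-carboxamide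
Conditions: Na2CO3 (2.2 equiv), DMF, rt, 16 h; pour into water, filter
Reagents that add atoms: none
Why: Haloform-type acyl transfer, in which the primary amine adds to the trichloromethyl ketone and CCl3⁻ leaves as chloroform, while the imidazolone and pyrrole N–H groups are not nucleophilic enough to compete; no stereocentre is formed.

Step 3
Reactants: 5 4,5-dibromo-N-[3-(2-oxo-2,3-dihydro-1H-imidazol-4-yl)propyl]-1H-pyrrole-2-carboxamide
Product: 7 dibromophakellstatin, via (5R,9R)-9-bromo-1-(4,5-dibromo-1H-pyrrole-2-carbonyl)-1,6,8-triazaspiro[4.4]nonan-7-one 6 (not isolated)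
Conditions: NBS (1.0 equiv, slow addition), TRIP (10 mol %, the enantiomer that delivers the drawn configuration), THF/CH2Cl2 1:1 (0.01 M), −60 °C, dark; then K2CO3 (3 equiv), DMF, −20 °C → rt
Reagents that add atoms: none
Why: Proposed new method: NBS hydrogen-bonded to the chiral phosphoric acid brominates the electron-rich ene-urea at C5, the resulting N-acyliminium ion at C4 stays in a contact ion pair with the chiral phosphate so that the amide N closes the pyrrolidine (5-exo, anti to Br) on one face and fixes the quaternary centre as R, and base then lets the pyrrolide N displace the activated C5 bromide on the only face a cis-fused ring allows, which gives the S C–H aminal centre; the closest known reaction types are the racemic halogen-mediated oxidative bis-cyclisation of dihydrooroidin-type precursors (Br2 or NBS, then base) and the chiral-phosphoric-acid-catalysed enantioselective bromination/amination of enecarbamates with NBS.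

## Compound list

1 | L-ornithine methyl ester dihydrochloride, methyl (2S)-2,5-diaminopentanoate·2HCl | Cl.Cl.COC(=O)[C@@H](N)CCCN | starting material
2 | (2S)-2,5-diaminopentanal dihydrochloride (in water, mainly as the hydrate) | Cl.Cl.N[C@@H](CCCN)C=O | intermediate
3 | 4-(3-aminopropyl)-1,3-dihydro-2H-imidazol-2-one hydrochloride (achiral) | Cl.NCCCC1=CNC(=O)N1 | intermediate
4 | 2,2,2-trichloro-1-(4,5-dibromo-1H-pyrrol-2-yl)ethan-1-one | O=C(c1cc(Br)c(Br)[nH]1)C(Cl)(Cl)Cl | starting material
5 | 4,5-dibromo-N-[3-(2-oxo-2,3-dihydro-1H-imidazol-4-yl)propyl]-1H-pyrrole-2-carboxamide (achiral) | O=C(NCCCC1=CNC(=O)N1)c1cc(Br)c(Br)[nH]1 | intermediate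
6 | (5R,9R)-9-bromo-1-(4,5-dibromo-1H-pyrrole-2-carbonyl)-1,6,8-triazaspiro[4.4]nonan-7-one (Br trans to the acylated pyrrolidine N) | O=C1N[C@H](Br)[C@]2(CCCN2C(=O)c3cc(Br)c(Br)[nH]3)N1 | intermediate
7 | dibromophakellstatin: 4,5-dibromopyrrole fused through N1/C2 to a pyrazinone, pyrrolidine fused at the amide N and the quaternary aminal carbon, imidazolidin-2-one cis-fused across the two aminal carbons; aminal C–H (C6) is S, quaternary aminal carbon (C10) is R | O=C1N[C@H]2n3c(cc(Br)c3Br)C(=O)N3CCC[C@]23N1 | target

Total step count: 3
Longest linear sequence: 3 steps (1 → 3 → 5 → 7)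

## Steps most likely to fail, with fallbacks

**Step 3 (highest risk).** The failure modes are:
- low ee, because 5 is poorly soluble in ion-pairing solvents and uncatalysed bromination competes;
- a sense of induction that has to be found by trial;
- attack of pyrrole C3 instead of N on the C5 cation if the second stage is not basic enough;
- over-bromination.

The fallback gives up catalyst control and resolves at the end. Setting out from 5, NBS (1.0 equiv) in TFA at 0 °C gives the racemic trans-bromo spiro-aminal F1. After evaporation, K2CO3 in MeOH/DMF closes the pyrazinone ring to racemic dibromophakellstatin F2. Preparative HPLC on an amylose tris(3,5-dimethylphenylcarbamate) phase separates the enantiomers, and the (6S,10R) enantiomer is 7, where the fallback comes back to the route.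

**Step 1.** The failure modes are over-reduction to the amino alcohol, self-condensation of the free amino aldehyde, mercury handling on scale, and partial carbamoylation of the δ-amine. The fallback reaches the aldehyde by hydride reduction of a protected ester. Setting out from 1, Boc2O (2.2 equiv) with NaHCO3 in dioxane/H2O gives methyl (2S)-2,5-bis[(tert-butoxycarbonyl)amino]pentanoate F3. DIBAL-H in toluene/CH2Cl2 at −78 °C gives di-tert-butyl [(4S)-5-oxopentane-1,4-diyl]dicarbamate F4. 4 M HCl in dioxane removes both Boc groups and delivers 2, where the fallback comes back to the route; the solution is diluted with water and taken through the cyanate stage of step 1 to 3.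

**Step 2.** The failure modes are the low solubility of the salt 3 in DMF, slow acyl transfer, and hydrolysis of 4. The fallback changes the acyl donor and the activation mode. Setting out from 4, NaOH in THF/H2O followed by HCl gives 4,5-dibromo-1H-pyrrole-2-carboxylic acid F5. This acid is coupled with 3 using EDC·HCl/HOBt and NaHCO3 in DMF at rt, and the fallback comes back to the route at 5.

## Further compounds

F1 | step 3 | racemic trans-9-bromo-1-(4,5-dibromo-1H-pyrrole-2-carbonyl)-1,6,8-triazaspiro[4.4]nonan-7-one (1:1 mixture of 6 and its mirror image) | O=C1N[C@H](Br)[C@]2(CCCN2C(=O)c3cc(Br)c(Br)[nH]3)N1.O=C1N[C@@H](Br)[C@@]2(CCCN2C(=O)c3cc(Br)c(Br)[nH]3)N1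
F2 | step 3 | racemic dibromophakellstatin (1:1 mixture of 7 and its mirror image) | O=C1N[C@H]2n3c(cc(Br)c3Br)C(=O)N3CCC[C@]23N1.O=C1N[C@@H]2n3c(cc(Br)c3Br)C(=O)N3CCC[C@@]23N1
F3 | step 1 | methyl (2S)-2,5-bis[(tert-butoxycarbonyl)amino]pentanoate | COC(=O)[C@@H](NC(=O)OC(C)(C)C)CCCNC(=O)OC(C)(C)C
F4 | step 1 | di-tert-butyl [(4S)-5-oxopentane-1,4-diyl]dicarbamate | O=C[C@@H](NC(=O)OC(C)(C)C)CCCNC(=O)OC(C)(C)C
F5 | step 2 | 4,5-dibromo-1H-pyrrole-2-carboxylic acid | OC(=O)c1cc(Br)c(Br)[nH]1
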